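**Retrosynthetic overview**
1. Target 22 comes from 19 by desilylation, acetylation and O-deallylation. The two C-methyls of 19 come from the primary alcohols of 1,4-diol 17 (OMs → H), and 17 from LiAlH4 opening of the trans-lactone 16/15.
2. Key C7–C8 bond: intermolecular aldol of the lithium enolate of (R)-β-arylmethyl-γ-butyrolactone 12 with veratraldehyde 13. It sets C8 trans to C8′ and C7 through a closed chair transition state.
3. Lactone 12 (C8′) comes from Evans alkylation of N-acyl oxazolidinone 7 with tert-butyl bromoacetate 8, reductive removal of the auxiliary and lactonisation. 7 comes from ferulic acid 1.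
4. Rings: the target has no ring besides the two purchased arenes. The only ring made is the temporary γ-butyrolactone (step 8), opened again in step 11.

Assumption: the SMILES is read as (1R,2S,3R)-1-(3,4-dimethoxyphenyl)-4-(4-hydroxy-3-methoxyphenyl)-2,3-dimethylbutyl acetate (7R,8S,8′R in lignan numbering; C7 = CHOAc, C8 and C8′ = CHMe).

**Route**

Step 1
Reactants: 1 ferulic acid
Product: 2 3-(4-hydroxy-3-methoxyphenyl)propanoic acid
Conditions: H2 (1 atm), 10% Pd/C, MeOH, rt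
Reagents that add atoms: none
Why: Heterogeneous catalytic hydrogenation saturates the conjugated C=C and leaves the arene and the acid untouched.

Step 2
Reactants: 2 3-(4-hydroxy-3-methoxyphenyl)propanoic acid
Product: 3 prop-2-enyl 3-[3-methoxy-4-(prop-2-enyloxy)phenyl]propanoate
Conditions: allyl bromide (2.5 equiv), K2CO3 (3 equiv), DMF, 50 °C
Reagents that add atoms: allyl bromide, C=CCBr
Why: Williamson etherification of the phenoxide and SN2 alkylation of the carboxylate both run cleanly with carbonate in DMF.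

Step 3
Reactants: 3 prop-2-enyl 3-[3-methoxy-4-(prop-2-enyloxy)phenyl]propanoate
Product: 4 3-[3-methoxy-4-(prop-2-enyloxy)phenyl]propanoic acid
Conditions: 2 M NaOH, THF/MeOH, rt; then 1 M HCl
Reagents that add atoms: sodium hydroxide, [Na+].[OH-]
Why: Saponification cleaves only the allyl ester, since the aryl allyl ether is inert to hydroxide.

Step 4
Reactants: 4 3-[3-methoxy-4-(prop-2-enyloxy)phenyl]propanoic acid
Product: 5 3-[3-methoxy-4-(prop-2-enyloxy)phenyl]propanoyl chloride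
Conditions: (COCl)2 (1.3 equiv), DMF (cat.), CH2Cl2, 0 °C to rt; evaporate, use crude
Reagents that add atoms: oxalyl chloride, O=C(Cl)C(=O)Cl
Why: DMF-catalysed (Vilsmeier-type) acid chloride formation gives only gaseous by-products and needs no Lewis acid that could trigger Friedel–Crafts cyclisation.

Step 5
Reactants: 5 3-[3-methoxy-4-(prop-2-enyloxy)phenyl]propanoyl chloride; 6 (4S)-4-benzyl-1,3-oxazolidin-2-one
Product: 7 (4S)-4-benzyl-3-{3-[3-methoxy-4-(prop-2-enyloxy)phenyl]propanoyl}-1,3-oxazolidin-2-one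
Conditions: Et3N (1.5 equiv), DMAP (0.1 equiv), CH2Cl2, 0 °C to rt
Reagents that add atoms: none
Why: DMAP-catalysed N-acylation of the Evans auxiliary by an acid chloride is a standard high-yielding reaction that does not touch the auxiliary stereocentre.

Step 6
Reactants: 7 (4S)-4-benzyl-3-{3-[3-methoxy-4-(prop-2-enyloxy)phenyl]propanoyl}-1,3-oxazolidin-2-one; 8 tert-butyl bromoacetate
Product: 10 tert-butyl (3R)-4-[(4S)-4-benzyl-2-oxo-1,3-oxazolidin-3-yl]-3-{[3-methoxy-4-(prop-2-enyloxy)phenyl]methyl}-4-oxobutanoate, via sodium Z-enolate 9 (not isolated)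
Conditions: NaHMDS (1.1 equiv), THF, −78 °C, 45 min; then 8 (2 equiv), −78 to −50 °C
Reagents that add atoms: none
Why: In this Evans asymmetric alkylation the chelated sodium Z-enolate is alkylated on the face opposite the C4 benzyl group, which sets the future C8′ as R (typically ≥95:5 dr).

Step 7
Reactants: 10 tert-butyl (3R)-4-[(4S)-4-benzyl-2-oxo-1,3-oxazolidin-3-yl]-3-{[3-methoxy-4-(prop-2-enyloxy)phenyl]methyl}-4-oxobutanoate
Product: 11 tert-butyl (3R)-4-hydroxy-3-{[3-methoxy-4-(prop-2-enyloxy)phenyl]methyl}butanoate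
Conditions: LiBH4 (1.5 equiv), MeOH (1.5 equiv), THF, 0 °C
Reagents that add atoms: none
Why: Reductive cleavage of the auxiliary with LiBH4 reduces the activated exocyclic imide carbonyl chemoselectively, while the hindered tert-butyl ester and the stereocentre are untouched.

Step 8
Reactants: 11 tert-butyl (3R)-4-hydroxy-3-{[3-methoxy-4-(prop-2-enyloxy)phenyl]methyl}butanoate
Product: 12 (4R)-4-{[3-methoxy-4-(prop-2-enyloxy)phenyl]methyl}oxolan-2-one
Conditions: p-TsOH·H2O (10 mol%), toluene, 80 °C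
Reagents that add atoms: none
Why: Acid-catalysed loss of isobutene from the tert-butyl ester and spontaneous lactonisation of the γ-hydroxy acid give the γ-butyrolactone without touching the stereocentre.

Step 9
Reactants: 12 (4R)-4-{[3-methoxy-4-(prop-2-enyloxy)phenyl]methyl}oxolan-2-one; 13 3,4-dimethoxybenzaldehyde
Product: 15 (3S,4R)-3-[(R)-(3,4-dimethoxyphenyl)(hydroxy)methyl]-4-{[3-methoxy-4-(prop-2-enyloxy)phenyl]methyl}oxolan-2-one, via lithium lactone enolate 14 (not isolated)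
Conditions: LDA (1.1 equiv, commercial solution), THF, −78 °C, 45 min; then 13 (1.3 equiv), −78 °C, 1 h; sat. NH4Cl at −78 °C; chromatography
Reagents that add atoms: none
Why: In this kinetic intermolecular aldol the aldehyde adds anti to the C4 arylmethyl group (C8 trans, 3S), and the ring-fixed E-enolate in a closed Zimmerman–Traxler chair favours the anti (threo, 7R) carbinol; selectivity at C7 is expected to be modest (about 2–4:1) and the minor 7-epimer is removed by chromatography.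

Step 10
Reactants: 15 (3S,4R)-3-[(R)-(3,4-dimethoxyphenyl)(hydroxy)methyl]-4-{[3-methoxy-4-(prop-2-enyloxy)phenyl]methyl}oxolan-2-one
Product: 16 (3S,4R)-3-[(R)-{[tert-butyl(dimethyl)silyl]oxy}(3,4-dimethoxyphenyl)methyl]-4-{[3-methoxy-4-(prop-2-enyloxy)phenyl]methyl}oxolan-2-one
Conditions: TBSOTf (1.5 equiv), 2,6-lutidine (2.5 equiv), CH2Cl2, −78 to 0 °C
Reagents that add atoms: tert-butyldimethylsilyl trifluoromethanesulfonate, CC(C)(C)[Si](C)(C)OS(=O)(=O)C(F)(F)F
Why: Silylation with the triflate and a hindered weak base avoids retro-aldol or elimination and masks the C7 hydroxyl, which would otherwise close a tetrahydrofuran in steps 12–13.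

Step 11
Reactants: 16 (3S,4R)-3-[(R)-{[tert-butyl(dimethyl)silyl]oxy}(3,4-dimethoxyphenyl)methyl]-4-{[3-methoxy-4-(prop-2-enyloxy)phenyl]methyl}oxolan-2-one
Product: 17 (2R,3R)-2-[(R)-{[tert-butyl(dimethyl)silyl]oxy}(3,4-dimethoxyphenyl)methyl]-3-{[3-methoxy-4-(prop-2-enyloxy)phenyl]methyl}butane-1,4-diol
Conditions: LiAlH4 (2 equiv), THF, 0 °C to rt; Fieser work-up
Reagents that add atoms: none
Why: Hydride reduction of the lactone to the 1,4-diol is faster than enolisation, so C8 and C8′ keep their configuration (the descriptor at C8 changes only through CIP priorities).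

Step 12
Reactants: 17 (2R,3R)-2-[(R)-{[tert-butyl(dimethyl)silyl]oxy}(3,4-dimethoxyphenyl)methyl]-3-{[3-methoxy-4-(prop-2-enyloxy)phenyl]methyl}butane-1,4-diol
Product: 18 (2R,3R)-2-[(R)-{[tert-butyl(dimethyl)silyl]oxy}(3,4-dimethoxyphenyl)methyl]-3-{[3-methoxy-4-(prop-2-enyloxy)phenyl]methyl}butane-1,4-diyl dimethanesulfonate
Conditions: MsCl (3 equiv), Et3N (4 equiv), CH2Cl2, 0 °C
Reagents that add atoms: methanesulfonyl chloride, CS(=O)(=O)Cl
Why: Sulfene-mediated mesylation of both primary alcohols at 0 °C is much faster than cyclisation of the mono-mesylate to a tetrahydrofuran.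

Step 13
Reactants: 18 (2R,3R)-2-[(R)-{[tert-butyl(dimethyl)silyl]oxy}(3,4-dimethoxyphenyl)methyl]-3-{[3-methoxy-4-(prop-2-enyloxy)phenyl]methyl}butane-1,4-diyl dimethanesulfonate
Product: 19 tert-butyl{[(1R,2S,3R)-1-(3,4-dimethoxyphenyl)-4-[3-methoxy-4-(prop-2-enyloxy)phenyl]-2,3-dimethylbutyl]oxy}dimethylsilane
Conditions: LiEt3BH (6 equiv), THF, 0 °C to rt
Reagents that add atoms: none
Why: SN2 hydride displacement of the two primary mesylates by Super-Hydride turns both CH2OMs groups into the C8 and C8′ methyls without touching any stereocentre.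

Step 14
Reactants: 19 tert-butyl{[(1R,2S,3R)-1-(3,4-dimethoxyphenyl)-4-[3-methoxy-4-(prop-2-enyloxy)phenyl]-2,3-dimethylbutyl]oxy}dimethylsilane
Product: 20 (1R,2S,3R)-1-(3,4-dimethoxyphenyl)-4-[3-methoxy-4-(prop-2-enyloxy)phenyl]-2,3-dimethylbutan-1-ol
Conditions: TBAF (1.5 equiv), THF, rt to 40 °C
Reagents that add atoms: none
Why: Fluoride-driven Si–O cleavage leaves the benzylic C–O bond intact, so 7R is retained.

Step 15
Reactants: 20 (1R,2S,3R)-1-(3,4-dimethoxyphenyl)-4-[3-methoxy-4-(prop-2-enyloxy)phenyl]-2,3-dimethylbutan-1-ol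
Product: 21 (1R,2S,3R)-1-(3,4-dimethoxyphenyl)-4-[3-methoxy-4-(prop-2-enyloxy)phenyl]-2,3-dimethylbutyl acetate
Conditions: Ac2O (3 equiv), pyridine, DMAP (cat.), CH2Cl2, 0 °C to rt
Reagents that add atoms: acetic anhydride, CC(=O)OC(C)=O
Why: DMAP-catalysed O-acylation under basic, non-ionising conditions acetylates the secondary benzylic alcohol with retention at C7.

Step 16
Reactants: 21 (1R,2S,3R)-1-(3,4-dimethoxyphenyl)-4-[3-methoxy-4-(prop-2-enyloxy)phenyl]-2,3-dimethylbutyl acetate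
Product: 22 (1R,2S,3R)-1-(3,4-dimethoxyphenyl)-4-(4-hydroxy-3-methoxyphenyl)-2,3-dimethylbutyl acetate
Conditions: Pd(PPh3)4 (5 mol%), morpholine (5 equiv), THF, rt
Reagents that add atoms: none
Why: Tsuji–Trost-type Pd(0) deallylation ionises only the aryl allyl ether and morpholine traps the π-allyl complex, under neutral room-temperature conditions that leave the benzylic acetate and the methyl ethers untouched.

**Compound list**
1 | ferulic acid, (E)-3-(4-hydroxy-3-methoxyphenyl)prop-2-enoic acid | COc1cc(/C=C/C(=O)O)ccc1O | starting material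
2 | 3-(4-hydroxy-3-methoxyphenyl)propanoic acid | COc1cc(CCC(=O)O)ccc1O | intermediate
3 | prop-2-enyl 3-[3-methoxy-4-(prop-2-enyloxy)phenyl]propanoate | C=CCOC(=O)CCc1ccc(OCC=C)c(OC)c1 | intermediate
4 | 3-[3-methoxy-4-(prop-2-enyloxy)phenyl]propanoic acid | OC(=O)CCc1ccc(OCC=C)c(OC)c1 | intermediate
5 | 3-[3-methoxy-4-(prop-2-enyloxy)phenyl]propanoyl chloride | ClC(=O)CCc1ccc(OCC=C)c(OC)c1 | intermediate
6 | (4S)-4-benzyl-1,3-oxazolidin-2-one | O=C1N[C@@H](Cc2ccccc2)CO1 | starting material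
7 | (4S)-4-benzyl-3-{3-[3-methoxy-4-(prop-2-enyloxy)phenyl]propanoyl}-1,3-oxazolidin-2-one | O=C(CCc1ccc(OCC=C)c(OC)c1)N1[C@@H](Cc2ccccc2)COC1=O | intermediate
8 | tert-butyl bromoacetate | CC(C)(C)OC(=O)CBr | starting material
9 | sodium (1Z)-1-[(4S)-4-benzyl-2-oxo-1,3-oxazolidin-3-yl]-3-[3-methoxy-4-(prop-2-enyloxy)phenyl]prop-1-en-1-olate (sodium Z-enolate of 7) | [Na+].[O-]/C(=C\Cc1ccc(OCC=C)c(OC)c1)N1[C@@H](Cc2ccccc2)COC1=O | intermediate
10 | tert-butyl (3R)-4-[(4S)-4-benzyl-2-oxo-1,3-oxazolidin-3-yl]-3-{[3-methoxy-4-(prop-2-enyloxy)phenyl]methyl}-4-oxobutanoate | CC(C)(C)OC(=O)C[C@@H](Cc1ccc(OCC=C)c(OC)c1)C(=O)N1[C@@H](Cc2ccccc2)COC1=O | intermediate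
11 | tert-butyl (3R)-4-hydroxy-3-{[3-methoxy-4-(prop-2-enyloxy)phenyl]methyl}butanoate | CC(C)(C)OC(=O)C[C@@H](Cc1ccc(OCC=C)c(OC)c1)CO | intermediate
12 | (4R)-4-{[3-methoxy-4-(prop-2-enyloxy)phenyl]methyl}oxolan-2-one | O=C1C[C@@H](Cc2ccc(OCC=C)c(OC)c2)CO1 | intermediate
13 | 3,4-dimethoxybenzaldehyde (veratraldehyde) | COc1ccc(C=O)cc1OC | starting material
14 | lithium (4R)-4-{[3-methoxy-4-(prop-2-enyloxy)phenyl]methyl}-4,5-dihydrofuran-2-olate (lithium enolate of 12) | [Li+].[O-]C1=C[C@@H](Cc2ccc(OCC=C)c(OC)c2)CO1 | intermediate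
15 | (3S,4R)-3-[(R)-(3,4-dimethoxyphenyl)(hydroxy)methyl]-4-{[3-methoxy-4-(prop-2-enyloxy)phenyl]methyl}oxolan-2-one | O=C1OC[C@H](Cc2ccc(OCC=C)c(OC)c2)[C@H]1[C@@H](O)c1ccc(OC)c(OC)c1 | intermediate
16 | (3S,4R)-3-[(R)-{[tert-butyl(dimethyl)silyl]oxy}(3,4-dimethoxyphenyl)methyl]-4-{[3-methoxy-4-(prop-2-enyloxy)phenyl]methyl}oxolan-2-one | O=C1OC[C@H](Cc2ccc(OCC=C)c(OC)c2)[C@H]1[C@@H](O[Si](C)(C)C(C)(C)C)c1ccc(OC)c(OC)c1 | intermediate
17 | (2R,3R)-2-[(R)-{[tert-butyl(dimethyl)silyl]oxy}(3,4-dimethoxyphenyl)methyl]-3-{[3-methoxy-4-(prop-2-enyloxy)phenyl]methyl}butane-1,4-diol | OC[C@H](Cc1ccc(OCC=C)c(OC)c1)[C@H](CO)[C@@H](O[Si](C)(C)C(C)(C)C)c1ccc(OC)c(OC)c1 | intermediate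
18 | (2R,3R)-2-[(R)-{[tert-butyl(dimethyl)silyl]oxy}(3,4-dimethoxyphenyl)methyl]-3-{[3-methoxy-4-(prop-2-enyloxy)phenyl]methyl}butane-1,4-diyl dimethanesulfonate | CS(=O)(=O)OC[C@H](Cc1ccc(OCC=C)c(OC)c1)[C@H](COS(C)(=O)=O)[C@@H](O[Si](C)(C)C(C)(C)C)c1ccc(OC)c(OC)c1 | intermediate
19 | tert-butyl{[(1R,2S,3R)-1-(3,4-dimethoxyphenyl)-4-[3-methoxy-4-(prop-2-enyloxy)phenyl]-2,3-dimethylbutyl]oxy}dimethylsilane | C[C@H](Cc1ccc(OCC=C)c(OC)c1)[C@H](C)[C@@H](O[Si](C)(C)C(C)(C)C)c1ccc(OC)c(OC)c1 | intermediate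
20 | (1R,2S,3R)-1-(3,4-dimethoxyphenyl)-4-[3-methoxy-4-(prop-2-enyloxy)phenyl]-2,3-dimethylbutan-1-ol | C[C@H](Cc1ccc(OCC=C)c(OC)c1)[C@H](C)[C@@H](O)c1ccc(OC)c(OC)c1 | intermediate
21 | (1R,2S,3R)-1-(3,4-dimethoxyphenyl)-4-[3-methoxy-4-(prop-2-enyloxy)phenyl]-2,3-dimethylbutyl acetate | C[C@H](Cc1ccc(OCC=C)c(OC)c1)[C@H](C)[C@@H](OC(C)=O)c1ccc(OC)c(OC)c1 | intermediate
22 | (1R,2S,3R)-1-(3,4-dimethoxyphenyl)-4-(4-hydroxy-3-methoxyphenyl)-2,3-dimethylbutyl acetate | COc1cc(C[C@@H](C)[C@H](C)[C@@H](OC(C)=O)c2ccc(OC)c(OC)c2)ccc1O | target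

**Step count and risks**
Total step count: 16. Longest linear sequence: 16 steps (1 → 22; 6, 8 and 13 are purchased).

Most likely to fail:

Step 9 (C7 selectivity of the aldol). Lithium lactone enolates often give only modest threo:erythro ratios with aryl aldehydes. The fallback sets out from 12 and comes back at 15. The enolate of 12 (LDA, 2.2 equiv, THF, −78 °C) is C-acylated with commercial 3,4-dimethoxybenzoyl chloride in a crossed Claisen-type condensation. This gives (3S,4R)-3-(3,4-dimethoxybenzoyl)-4-{[3-methoxy-4-(prop-2-enyloxy)phenyl]methyl}oxolan-2-one F1, whose acidic C3 settles trans to the C4 substituent. The aryl ketone is then reduced with L-Selectride (THF, −78 °C). This bulky, non-chelating hydride should add in the Felkin–Anh sense anti to the lactone carbonyl and so give the threo (7R) alcohol 15; chelating reductants such as Zn(BH4)2 must be avoided because they give the 7-epimer. Unwanted 7-epimer from step 9 can be fed into the same ketone by Dess–Martin oxidation.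

Step 13 (double hydride displacement). Possible problems are S–O cleavage, leading to tetrahydrofuran closure, and sluggish SN2 at the β-branched centres. The fallback sets out from 18 and comes back at 19. Finkelstein exchange (NaI, butanone, reflux) gives tert-butyl{[(1R,2S,3R)-1-(3,4-dimethoxyphenyl)-4-iodo-2-(iodomethyl)-3-{[3-methoxy-4-(prop-2-enyloxy)phenyl]methyl}butyl]oxy}dimethylsilane F2. Radical dehalogenation (Bu3SnH, AIBN, toluene, 80 °C) then delivers 19 without any ionic intermediate.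

Step 16 (deallylation next to an electron-rich benzylic acetate). The fallback sets out from 20 and comes back at 22. The allyl group is removed first (Pd(PPh3)4, morpholine, THF, rt) to give 4-[(2R,3S,4R)-4-(3,4-dimethoxyphenyl)-4-hydroxy-2,3-dimethylbutyl]-2-methoxyphenol F3. Exhaustive acetylation (Ac2O, pyridine, DMAP) gives 4-[(2R,3S,4R)-4-(acetyloxy)-4-(3,4-dimethoxyphenyl)-2,3-dimethylbutyl]-2-methoxyphenyl acetate F4. The much more reactive aryl acetate is then cleaved selectively by aminolysis with pyrrolidine (1.2 equiv, CH2Cl2, 0 °C), leaving the secondary alkyl acetate of 22.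

**Further compounds**
F1 | step 9 | (3S,4R)-3-(3,4-dimethoxybenzoyl)-4-{[3-methoxy-4-(prop-2-enyloxy)phenyl]methyl}oxolan-2-one | O=C1OC[C@H](Cc2ccc(OCC=C)c(OC)c2)[C@H]1C(=O)c1ccc(OC)c(OC)c1
F2 | step 13 | tert-butyl{[(1R,2S,3R)-1-(3,4-dimethoxyphenyl)-4-iodo-2-(iodomethyl)-3-{[3-methoxy-4-(prop-2-enyloxy)phenyl]methyl}butyl]oxy}dimethylsilane | IC[C@H](Cc1ccc(OCC=C)c(OC)c1)[C@H](CI)[C@@H](O[Si](C)(C)C(C)(C)C)c1ccc(OC)c(OC)c1
F3 | step 16 | 4-[(2R,3S,4R)-4-(3,4-dimethoxyphenyl)-4-hydroxy-2,3-dimethylbutyl]-2-methoxyphenol | C[C@H](Cc1ccc(O)c(OC)c1)[C@H](C)[C@@H](O)c1ccc(OC)c(OC)c1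
F4 | step 16 | 4-[(2R,3S,4R)-4-(acetyloxy)-4-(3,4-dimethoxyphenyl)-2,3-dimethylbutyl]-2-methoxyphenyl acetate | C[C@H](Cc1ccc(OC(C)=O)c(OC)c1)[C@H](C)[C@@H](OC(C)=O)c1ccc(OC)c(OC)c1
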